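**Plan**

- The target is a linear chain of seven oxygenated benzene rings, A (the 2,4,6-trihydroxyphenoxy end) to G, held by six diaryl ether bonds. Seventeen hydroxyls travel as methyl ethers, one arises by a late Dakin oxidation, and the last step is a global demethylation.
- Retrosynthesis cuts the O–C1 and C5–O bonds of ring B first, then in turn C2(C)–O–C1(D), C4(D)–O–C1(E), C2(E)–O–C1(F) and C5(F)–O–C1(G).
- Ring B has oxygen on C1, C3, C4 and C5. C4 is para to C1 and ortho to C3 and C5, so a formyl group on C4 activates a fluorine on each of these three carbons and afterwards becomes the C4 hydroxyl; 2,4,6-trifluorobenzaldehyde is therefore ring B.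
- Forward, the chain grows G→F→E→D→C by four copper-catalysed couplings of a phenol with a bromobenzaldehyde, each followed by Baeyer–Villiger/Dakin conversion of the formyl group into the next phenol (steps 1–8). The pentamer phenol, the ring A phenol and the trifluoro core are joined in one pot (step 9); methoxide, Dakin oxidation and BBr3 finish (steps 10–12).
- No ring is formed and the target has no stereocentre, so there is no stereochemistry to set.

Key step: step 9

Remark: the diaryl ether axes rotate freely, so the SMILES needs no stereodescriptors; the three bromobenzaldehydes used are taken as purchased catalogue compounds.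

**Route**

Step 1
Reactants: 1 3,4,5-trimethoxyphenol (ring G); 2 3-bromo-4,5-dimethoxybenzaldehyde (ring F)
Product: 3 3,4-dimethoxy-5-(3,4,5-trimethoxyphenoxy)benzaldehyde (F–G aldehyde)
Conditions: CuI (10 mol %), N,N-dimethylglycine (30 mol %), Cs2CO3, dioxane, 100 °C, argon
Reagents that add atoms: none
Why: Ullmann-type copper-catalysed diaryl ether coupling of an unhindered, electron-rich phenol with an aryl bromide that has a single ortho substituent is routine under amino acid ligation, and the formyl group is inert to carbonate base.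

Step 2
Reactants: 3 F–G aldehyde
Product: 5 3,4-dimethoxy-5-(3,4,5-trimethoxyphenoxy)phenol (F–G phenol), via F–G aryl formate 4 (not isolated)
Conditions: mCPBA, CH2Cl2, 0 °C to rt; aqueous wash; then K2CO3 (cat.), MeOH, rt
Reagents that add atoms: mCPBA, O=C(OO)c1cccc(Cl)c1
Why: Baeyer–Villiger (Dakin-type) oxidation in which the aryl group, made electron-rich by its para methoxy group, migrates in the Criegee adduct in preference to hydride, the labile aryl formate then being methanolysed by catalytic carbonate.

Step 3
Reactants: 5 F–G phenol; 6 2-bromo-3,4,5-trimethoxybenzaldehyde (ring E)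
Product: 7 2-[3,4-dimethoxy-5-(3,4,5-trimethoxyphenoxy)phenoxy]-3,4,5-trimethoxybenzaldehyde (E–G aldehyde)
Conditions: CuI (10 mol %), N,N-dimethylglycine (30 mol %), Cs2CO3, dioxane, 105 °C, argon
Reagents that add atoms: none
Why: Ullmann-type coupling in which the C–Br bond is activated by the ortho formyl group and the nucleophile is a phenol with both ortho positions free, which offsets the methoxy group flanking the bromide.

Step 4
Reactants: 7 E–G aldehyde
Product: 9 2-[3,4-dimethoxy-5-(3,4,5-trimethoxyphenoxy)phenoxy]-3,4,5-trimethoxyphenol (E–G phenol), via E–G aryl formate 8 (not isolated)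
Conditions: mCPBA, CH2Cl2, 0 °C to rt; aqueous wash; then K2CO3 (cat.), MeOH, rt
Reagents that add atoms: mCPBA, O=C(OO)c1cccc(Cl)c1
Why: Baeyer–Villiger (Dakin-type) oxidation, aryl migration being favoured by the para methoxy and ortho aryloxy groups of ring E; the other rings carry no oxidisable function.

Step 5
Reactants: 9 E–G phenol; 10 4-bromo-3,5-dimethoxybenzaldehyde (ring D)
Product: 11 tetramer aldehyde D–G (3,5-dimethoxybenzaldehyde bearing at C4 the aryloxy group of phenol 9)
Conditions: CuI (20 mol %), picolinic acid (40 mol %), K3PO4, DMSO, 100 °C, argon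
Reagents that add atoms: none
Why: Ullmann-type coupling under the picolinic acid conditions developed for hindered partners, in which the para formyl group eases activation of the C–Br bond that lies between two methoxy groups.

Step 6
Reactants: 11 tetramer aldehyde D–G
Product: 13 tetramer phenol D–G (hydroxyl on ring D carbon 1), via D–G aryl formate 12 (not isolated)
Conditions: mCPBA, CH2Cl2, 0 °C to rt; aqueous wash; then K2CO3 (cat.), MeOH, rt
Reagents that add atoms: mCPBA, O=C(OO)c1cccc(Cl)c1
Why: Baeyer–Villiger (Dakin-type) oxidation of a 4-oxygenated 3,5-dimethoxybenzaldehyde, the same substitution type as in the standard conversion of 3,4,5-trimethoxybenzaldehyde into its phenol.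

Step 7
Reactants: 13 tetramer phenol D–G; 6 2-bromo-3,4,5-trimethoxybenzaldehyde (ring C)
Product: 14 pentamer aldehyde C–G (3,4,5-trimethoxybenzaldehyde bearing at C2 the aryloxy group of phenol 13)
Conditions: CuI (10 mol %), N,N-dimethylglycine (30 mol %), Cs2CO3, dioxane, 105 °C, argon
Reagents that add atoms: none
Why: Ullmann-type coupling as in step 3, again between an ortho-formyl-activated bromide and a phenol whose hydroxyl has two free ortho positions.

Step 8
Reactants: 14 pentamer aldehyde C–G
Product: 16 pentamer phenol C–G (free hydroxyl on ring C carbon 1), via C–G aryl formate 15 (not isolated)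
Conditions: mCPBA, CH2Cl2, 0 °C to rt; aqueous wash; then K2CO3 (cat.), MeOH, rt
Reagents that add atoms: mCPBA, O=C(OO)c1cccc(Cl)c1
Why: Baeyer–Villiger (Dakin-type) oxidation as in step 4, which turns the formyl carbon of ring C into the hydroxyl needed as the nucleophile of the next step.

Step 9
Reactants: 17 2,4,6-trifluorobenzaldehyde (ring B); 18 2,4,6-trimethoxyphenol (ring A); 16 pentamer phenol C–G
Product: 20 heptamer fluoroaldehyde (2-fluoro-4-(2,4,6-trimethoxyphenoxy)benzaldehyde bearing at C6 the aryloxy group of phenol 16), via 2,6-difluoro-4-(2,4,6-trimethoxyphenoxy)benzaldehyde 19 (not isolated)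
Conditions: 17, 18 (1 equiv), Cs2CO3, DMSO, 20 °C, argon; then 16 (1 equiv), Cs2CO3, 70 °C, same pot
Reagents that add atoms: none
Why: Each displacement is an addition–elimination in which the phenoxide adds to a C–F carbon, the charge of the Meisenheimer anion is taken up by the formyl group (para for the first attack, ortho for the second) and fluoride leaves. The closest known reaction type is the SNAr of phenoxides on ortho- and para-fluorobenzaldehydes and the stepwise substitution of polyfluoroarenes. No ring is closed and no stereocentre is formed; the two aryl C–O bonds O–C1 and C5–O of ring B are made. The step needs para-before-ortho regioselectivity and one substitution per stage: the phenoxide of 18, flanked by two methoxy groups and used as a free caesium phenoxide in DMSO, should go to the para carbon, which is the most activated and the only one not next to the formyl group. After that the two remaining fluorines are equivalent, so the phenoxide of 16 can give only one product, and each aryloxy group donates into the ring so that a third displacement should be slow at 70 °C when the phenols are used in equimolar amounts.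

Step 10
Reactants: 20 heptamer fluoroaldehyde
Product: 21 heptamer methoxyaldehyde (2-methoxy-4,6-bis(aryloxy)benzaldehyde as ring B)
Conditions: NaOMe, THF–MeOH, 60 °C
Reagents that add atoms: sodium methoxide, C[O-].[Na+]
Why: SNAr of the last ortho fluorine by methoxide, in which the C–F carbon is the most electrophilic site and fluoride the best nucleofuge of the addition-limited process, so the two aryloxy groups should stay in place.

Step 11
Reactants: 21 heptamer methoxyaldehyde
Product: 23 heptamer phenol (free hydroxyl on ring B carbon 4 and seventeen methyl ethers), via heptamer aryl formate 22 (not isolated)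
Conditions: mCPBA (1.1 equiv), CH2Cl2, 0 °C; aqueous wash; then K2CO3 (cat.), MeOH, rt, argon
Reagents that add atoms: mCPBA, O=C(OO)c1cccc(Cl)c1
Why: Baeyer–Villiger (Dakin-type) oxidation of a 2,4,6-trioxygenated benzaldehyde, a highly migration-prone aryl group, the phenol being released only after the peracid is removed so that the para-aryloxyphenol is not oxidised further.

Step 12
Reactants: 23 heptamer phenol
Product: 24 target octadecaphenol CNP0137585.0
Conditions: BBr3 (excess), CH2Cl2, −78 °C to rt, argon; then H2O, 0 °C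
Reagents that add atoms: none
Why: Lewis acid-mediated cleavage of aryl methyl ethers with BBr3, in which bromide attacks the methyl carbon of each O–boron adduct, while the diaryl ether bonds survive because their aryl carbons cannot undergo this displacement.

**Compound list**

1 | 3,4,5-trimethoxyphenol (ring G) | COc1cc(O)cc(OC)c1OC | starting material
2 | 3-bromo-4,5-dimethoxybenzaldehyde (ring F) | O=Cc1cc(Br)c(OC)c(OC)c1 | starting material
3 | 3,4-dimethoxy-5-(3,4,5-trimethoxyphenoxy)benzaldehyde (F–G aldehyde) | O=Cc1cc(OC)c(OC)c(Oc2cc(OC)c(OC)c(OC)c2)c1 | intermediate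
4 | 3,4-dimethoxy-5-(3,4,5-trimethoxyphenoxy)phenyl formate (F–G aryl formate) | O=COc1cc(OC)c(OC)c(Oc2cc(OC)c(OC)c(OC)c2)c1 | intermediate
5 | 3,4-dimethoxy-5-(3,4,5-trimethoxyphenoxy)phenol (F–G phenol) | Oc1cc(OC)c(OC)c(Oc2cc(OC)c(OC)c(OC)c2)c1 | intermediate
6 | 2-bromo-3,4,5-trimethoxybenzaldehyde (rings E and C) | O=Cc1cc(OC)c(OC)c(OC)c1Br | starting material
7 | 2-[3,4-dimethoxy-5-(3,4,5-trimethoxyphenoxy)phenoxy]-3,4,5-trimethoxybenzaldehyde (E–G aldehyde) | O=Cc1cc(OC)c(OC)c(OC)c1Oc1cc(OC)c(OC)c(Oc2cc(OC)c(OC)c(OC)c2)c1 | intermediate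
8 | E–G aryl formate | O=COc1cc(OC)c(OC)c(OC)c1Oc1cc(OC)c(OC)c(Oc2cc(OC)c(OC)c(OC)c2)c1 | intermediate
9 | 2-[3,4-dimethoxy-5-(3,4,5-trimethoxyphenoxy)phenoxy]-3,4,5-trimethoxyphenol (E–G phenol) | Oc1cc(OC)c(OC)c(OC)c1Oc1cc(OC)c(OC)c(Oc2cc(OC)c(OC)c(OC)c2)c1 | intermediate
10 | 4-bromo-3,5-dimethoxybenzaldehyde (ring D) | O=Cc1cc(OC)c(Br)c(OC)c1 | starting material
11 | tetramer aldehyde D–G | O=Cc1cc(OC)c(Oc2cc(OC)c(OC)c(OC)c2Oc2cc(OC)c(OC)c(Oc3cc(OC)c(OC)c(OC)c3)c2)c(OC)c1 | intermediate
12 | D–G aryl formate | O=COc1cc(OC)c(Oc2cc(OC)c(OC)c(OC)c2Oc2cc(OC)c(OC)c(Oc3cc(OC)c(OC)c(OC)c3)c2)c(OC)c1 | intermediate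
13 | tetramer phenol D–G | Oc1cc(OC)c(Oc2cc(OC)c(OC)c(OC)c2Oc2cc(OC)c(OC)c(Oc3cc(OC)c(OC)c(OC)c3)c2)c(OC)c1 | intermediate
14 | pentamer aldehyde C–G | O=Cc1cc(OC)c(OC)c(OC)c1Oc1cc(OC)c(Oc2cc(OC)c(OC)c(OC)c2Oc2cc(OC)c(OC)c(Oc3cc(OC)c(OC)c(OC)c3)c2)c(OC)c1 | intermediate
15 | C–G aryl formate | O=COc1cc(OC)c(OC)c(OC)c1Oc1cc(OC)c(Oc2cc(OC)c(OC)c(OC)c2Oc2cc(OC)c(OC)c(Oc3cc(OC)c(OC)c(OC)c3)c2)c(OC)c1 | intermediate
16 | pentamer phenol C–G | Oc1cc(OC)c(OC)c(OC)c1Oc1cc(OC)c(Oc2cc(OC)c(OC)c(OC)c2Oc2cc(OC)c(OC)c(Oc3cc(OC)c(OC)c(OC)c3)c2)c(OC)c1 | intermediate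
17 | 2,4,6-trifluorobenzaldehyde (ring B) | O=Cc1c(F)cc(F)cc1F | starting material
18 | 2,4,6-trimethoxyphenol (ring A) | COc1cc(OC)c(O)c(OC)c1 | starting material
19 | 2,6-difluoro-4-(2,4,6-trimethoxyphenoxy)benzaldehyde | O=Cc1c(F)cc(Oc2c(OC)cc(OC)cc2OC)cc1F | intermediate
20 | heptamer fluoroaldehyde | O=Cc1c(F)cc(Oc2c(OC)cc(OC)cc2OC)cc1Oc1cc(OC)c(OC)c(OC)c1Oc1cc(OC)c(Oc2cc(OC)c(OC)c(OC)c2Oc2cc(OC)c(OC)c(Oc3cc(OC)c(OC)c(OC)c3)c2)c(OC)c1 | intermediate
21 | heptamer methoxyaldehyde | O=Cc1c(OC)cc(Oc2c(OC)cc(OC)cc2OC)cc1Oc1cc(OC)c(OC)c(OC)c1Oc1cc(OC)c(Oc2cc(OC)c(OC)c(OC)c2Oc2cc(OC)c(OC)c(Oc3cc(OC)c(OC)c(OC)c3)c2)c(OC)c1 | intermediate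
22 | heptamer aryl formate | O=COc1c(OC)cc(Oc2c(OC)cc(OC)cc2OC)cc1Oc1cc(OC)c(OC)c(OC)c1Oc1cc(OC)c(Oc2cc(OC)c(OC)c(OC)c2Oc2cc(OC)c(OC)c(Oc3cc(OC)c(OC)c(OC)c3)c2)c(OC)c1 | intermediate
23 | heptamer phenol (heptadecamethyl ether of the target) | Oc1c(OC)cc(Oc2c(OC)cc(OC)cc2OC)cc1Oc1cc(OC)c(OC)c(OC)c1Oc1cc(OC)c(Oc2cc(OC)c(OC)c(OC)c2Oc2cc(OC)c(OC)c(Oc3cc(OC)c(OC)c(OC)c3)c2)c(OC)c1 | intermediate
24 | CNP0137585.0 | Oc1cc(O)c(Oc2cc(O)c(O)c(Oc3cc(O)c(O)c(O)c3Oc3cc(O)c(Oc4cc(O)c(O)c(O)c4Oc4cc(O)c(O)c(Oc5cc(O)c(O)c(O)c5)c4)c(O)c3)c2)c(O)c1 | target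

**Step count**

Total steps: 12. Longest linear sequence: 12 steps (from 1 and 2 to 24).

**Steps most likely to fail**

Step 9. The first phenoxide may attack an ortho carbon next to the formyl group in competition with the para carbon, or a second ring A phenoxide may enter before the pentamer is added; either gives regioisomeric heptamers that are hard to separate. The fallback fixes the regiochemistry by building the ring B aldehyde in the reverse order. It sets out from 18, which is coupled with purchased 1-bromo-3,5-difluorobenzene (Fc1cc(F)cc(Br)c1) using CuI, picolinic acid and K3PO4 in DMSO at 90 °C to give 1,3-difluoro-5-(2,4,6-trimethoxyphenoxy)benzene F1. Directed lithiation between the two fluorines with LDA in THF at −78 °C and quenching with DMF should then give 19 as a single isomer, now isolated. Its SNAr with 16 (Cs2CO3, DMSO, 70 °C) returns to the route at 20.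

Step 5. Bond formation at the bromide flanked by two methoxy groups may be so slow that protodebromination of 10 and oxidative loss of the phenoxide take over. The fallback replaces the copper coupling with an uncatalysed addition–elimination on a different electrophile. It sets out from 9, which is heated with the known fluoro analogue 4-fluoro-3,5-dimethoxybenzaldehyde (O=Cc1cc(OC)c(F)c(OC)c1, taken as a purchased reagent) and Cs2CO3 in DMSO at 130 °C. The para formyl group stabilises the Meisenheimer anion, and the reaction returns to the route directly at 11 (no new compound, F0).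

Step 12. Cleavage of seventeen methyl ethers may stop short of completion, and the free polyphenol may oxidise in air or be lost on chromatography. The fallback isolates the product in protected form. It sets out from 23: after the BBr3 treatment and quench the crude material is acetylated with acetic anhydride in pyridine to give the octadecaacetate of the target F2, which is stable and can be purified on silica, where under-demethylated acetates are separated. Acid-catalysed methanolysis (cat. HCl, degassed MeOH, 40 °C) then releases the phenols and returns to the route at 24.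

**Further compounds**

F1 | step 9 | 1,3-difluoro-5-(2,4,6-trimethoxyphenoxy)benzene | COc1cc(OC)c(Oc2cc(F)cc(F)c2)c(OC)c1
F0 | step 5 | none | none
F2 | step 12 | octadecaacetate of the target | CC(=O)Oc1cc(OC(C)=O)c(Oc2cc(OC(C)=O)c(OC(C)=O)c(Oc3cc(OC(C)=O)c(OC(C)=O)c(OC(C)=O)c3Oc3cc(OC(C)=O)c(Oc4cc(OC(C)=O)c(OC(C)=O)c(OC(C)=O)c4Oc4cc(OC(C)=O)c(OC(C)=O)c(Oc5cc(OC(C)=O)c(OC(C)=O)c(OC(C)=O)c5)c4)c(OC(C)=O)c3)c2)c(OC(C)=O)c1
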